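## Plan

1. **Cuts.** Six benzyl ethers and a lower-unit 3,4-carbonate come off last. The interflavanyl bond C4(upper)–C6(lower) is cut as a Friedel–Crafts union of an upper flavan-4-yl cation with a protected all-cis flavan-3,4-diol. Both halves share the 7,8,4'-oxygenation and the same spatial sense at C2, so both are traced to one (2S)-flavanone. In that flavanone ring C is cut at C2–C3 and O1–C8a.
2. **Enabling feature.** At the C4-ketone level ring C is a benzo-fused 2,3-dihydro-4-pyranone, O1–C8a=C4a–C4(=O)–C3. With fluorine on C8a of ring A (ortho to the acyl-bearing C4a) and C3=C4 as a silyl enol ether, the arene is an embedded 1-alkoxy-3-silyloxydiene: C3 is nucleophilic, C8a is an SNAr site. The helpers are the fluorine, the silyl group and the C4 oxygen; the C4 oxygen later serves as the leaving group of the upper unit and as the origin of the C3=C4 alkene of the lower unit.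
3. **Forward order.** Ring A (from 3-fluorocatechol) is acetylated; ring C closes onto the ring B aldehyde in one operation; reduction gives a flavan-4-ol that is used twice, directly as the electrophile and, after dehydration and cis-hydroxylation, as the nucleophile; union, then deprotection.
4. **Stereochemistry.** C2 of both units comes from the catalyst-controlled aldol addition. Lower C3/C4 come from a Woodward cis-hydroxylation, which delivers the diol to the face of the 2-aryl group. Upper C4 comes from pseudoaxial attack on the cation, trans to the 2-aryl group.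

Key step: step 4

Assumption: the (4R)-oxazaborolidinone made from (R)-tryptophan is taken to expose the Si face of the coordinated aldehyde and so give the S aldol; should a test reaction show the opposite sense, its (4S) enantiomer is used with no other change.

## Route

Step 1
Reactants: 1 3-fluorobenzene-1,2-diol (3-fluorocatechol)
Product: 2 1,2-bis(benzyloxy)-3-fluorobenzene
Conditions: BnBr, K2CO3, DMF, 60 °C
Reagents that add atoms: benzyl bromide, BrCc1ccccc1
Why: Williamson ether synthesis of both phenols with a benzylic bromide; benzyl ethers are chosen because all six can be removed together at the end by hydrogenolysis.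

Step 2
Reactants: 2 1,2-bis(benzyloxy)-3-fluorobenzene
Product: 4 1-[3,4-bis(benzyloxy)-2-fluorophenyl]ethan-1-one, via aryllithium 3 (not isolated)
Conditions: n-BuLi, THF, −78 °C; then MeC(O)N(OMe)Me, −78 → 0 °C; then H2O
Reagents that add atoms: N-methoxy-N-methylacetamide, CON(C)C(C)=O
Why: Fluorine-directed ortho-lithiation, in which the ring hydrogen next to fluorine is the most acidic in THF and the ortho-fluoroaryllithium is kept at −78 °C so that it does not lose LiF, followed by acylation with an N-methoxy-N-methylamide, whose chelated tetrahedral adduct stops the addition at the ketone.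

Step 3
Reactants: 4 1-[3,4-bis(benzyloxy)-2-fluorophenyl]ethan-1-one
Product: 5 ({1-[3,4-bis(benzyloxy)-2-fluorophenyl]ethenyl}oxy)trimethylsilane
Conditions: TMSOTf, Et3N, CH2Cl2, 0 °C
Reagents that add atoms: trimethylsilyl trifluoromethanesulfonate, C[Si](C)(C)OS(=O)(=O)C(F)(F)F
Why: Soft enolisation of the methyl ketone with a silyl triflate and a tertiary amine gives the only possible silyl enol ether, the nucleophile for the Mukaiyama aldol addition.

Step 4
Reactants: 5 ({1-[3,4-bis(benzyloxy)-2-fluorophenyl]ethenyl}oxy)trimethylsilane; 6 4-(benzyloxy)benzaldehyde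
Product: 8 (2S)-7,8-bis(benzyloxy)-2-[4-(benzyloxy)phenyl]-2,3-dihydro-4H-chromen-4-one, via silyl aldolate 7 (not isolated)
Conditions: (4R)-2-butyl-4-(1H-indol-3-ylmethyl)-3-(4-methylphenylsulfonyl)-1,3,2-oxazaborolidin-5-one (20 mol %), EtCN, −78 °C; then Bu4N[Ph3SiF2] (0.5 equiv), THF, −78 → 0 °C
Reagents that add atoms: none
Why: Proposed new method: enol ether 5 is an arene-embedded analogue of a 1-alkoxy-3-silyloxybutadiene (C3=C4(OSiMe3)–C4a=C8a–F), so a catalytic Mukaiyama aldol addition of its CH2 terminus to the boron-activated aldehyde forms C2–C3 and, by silyl transfer, gives O-silyl aldolate 7, from which fluoride unmasks the C2 alkoxide next to the C8a–F bond. The alkoxide adds to C8a, the β-carbon of the aryl ketone (6-endo-trig addition–elimination, an SNAr through a Meisenheimer adduct stabilised by the C4 carbonyl), and the expelled fluoride desilylates the next molecule of 7, so that Me3SiF is the only co-product. The closest known reaction types are the aldol–dihydropyranone annulation of aldehydes with 1-methoxy-3-silyloxybutadiene under the same class of oxazaborolidinone catalyst and the fluoride-triggered SNAr etherification of ortho-acyl aryl fluorides by silyl ethers. The new stereocentre C2 is set by the catalyst, which shields one face of the coordinated aldehyde so that the enol ether attacks the Si face (S configuration), and the ring closure does not touch it. The step needs the alkoxide to cyclise faster than it fragments by retro-aldol cleavage or is lost through enolisation and elimination to the chalcone; generating it from the silyl ether under aprotic conditions at low temperature with no free base, next to the only ring carbon that carries a leaving group and is activated by the ortho acyl group, should secure this.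

Step 5
Reactants: 8 (2S)-7,8-bis(benzyloxy)-2-[4-(benzyloxy)phenyl]-2,3-dihydro-4H-chromen-4-one
Product: 9 (2S,4S)-7,8-bis(benzyloxy)-2-[4-(benzyloxy)phenyl]-3,4-dihydro-2H-chromen-4-ol
Conditions: NaBH4, MeOH/THF, 0 °C
Reagents that add atoms: none
Why: Hydride reduction of the chroman-4-one by axial attack should give mainly the 2,4-cis alcohol (equatorial hydroxyl), and either C4 epimer serves later because C4 becomes planar in steps 6 and 9.

Step 6
Reactants: 9 (2S,4S)-7,8-bis(benzyloxy)-2-[4-(benzyloxy)phenyl]-3,4-dihydro-2H-chromen-4-ol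
Product: 10 (2S)-7,8-bis(benzyloxy)-2-[4-(benzyloxy)phenyl]-2H-chromene
Conditions: methyl N-(triethylammoniosulfonyl)carbamate, THF, 50 °C, exclusion of light
Reagents that add atoms: none
Why: Dehydration through the sulfamate ester (syn elimination, or ionisation of the para-alkoxybenzylic ester and loss of H3) gives the conjugated 2H-chromene under non-acidic conditions that leave C2 untouched.

Step 7
Reactants: 10 (2S)-7,8-bis(benzyloxy)-2-[4-(benzyloxy)phenyl]-2H-chromene
Product: 13 (2R,3R,4R)-7,8-bis(benzyloxy)-2-[4-(benzyloxy)phenyl]-3,4-dihydro-2H-chromene-3,4-diol, via iodo acetate 11 (not isolated), via hydroxy acetate 12 (not isolated)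
Conditions: I2, AgOAc, AcOH, rt, dark; then AcOH/H2O, 50 °C; then K2CO3, MeOH, rt
Reagents that add atoms: silver acetate (source of both diol oxygens), CC(=O)[O-].[Ag+]
Why: Woodward cis-hydroxylation, in which iodine adds to C3 from the face opposite to the 2-aryl group and acetate adds to benzylic C4, the acetate then displaces iodide at C3 with inversion (silver-assisted) to form a cis-fused acetoxonium ion on the aryl face, and water opens it to the cis hydroxy acetate, so that after methanolysis both hydroxyls are cis to the 2-aryl group, the face that osmium tetroxide would not reach.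

Step 8
Reactants: 13 (2R,3R,4R)-7,8-bis(benzyloxy)-2-[4-(benzyloxy)phenyl]-3,4-dihydro-2H-chromene-3,4-diol
Product: 14 cyclic 3,4-carbonate of diol 13 (cis-fused 1,3-dioxolan-2-one on C3/C4; all three ring substituents cis)
Conditions: 1,1'-carbonyldiimidazole, DMAP (cat.), CH2Cl2, rt
Reagents that add atoms: 1,1'-carbonyldiimidazole, O=C(n1ccnc1)n1ccnc1
Why: Carbonylation of the cis-1,2-diol gives the cis-fused five-membered carbonate, which ties back the benzylic C4 oxygen against ionisation and masks both hydroxyls against O-alkylation in the acid-mediated union.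

Step 9
Reactants: 9 (2S,4S)-7,8-bis(benzyloxy)-2-[4-(benzyloxy)phenyl]-3,4-dihydro-2H-chromen-4-ol (portion kept from step 5); 14 cyclic 3,4-carbonate of diol 13
Product: 15 hexa-O-benzyl ether lower-3,4-carbonate of the target (C4 of the upper flavan bonded to C6 of the lower unit; upper 4-aryl trans to upper 2-aryl)
Conditions: TMSOTf (0.2 equiv), 4 Å molecular sieves, CH2Cl2, −78 → −40 °C; slow addition of 9 to 14 (3 equiv)
Reagents that add atoms: none
Why: Friedel–Crafts alkylation as in established interflavanyl bond formation, in which acid ionises 9 to the flavan-4-yl cation stabilised by O1 and the para 7-benzyloxy group, C6 of 14 (ortho to 7-OBn and para to O1, whereas C5 is peri-hindered) attacks it pseudoaxially trans to the equatorial 2-aryl group, which should set upper C4 as 2,4-trans, and the excess of 14 competes against attack by ring A of a second molecule of 9.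

Step 10
Reactants: 15 hexa-O-benzyl ether lower-3,4-carbonate of the target
Product: 16 hexa-O-benzyl ether of the target (all six phenols benzylated; lower 3,4-diol free)
Conditions: K2CO3, MeOH/THF, rt
Reagents that add atoms: none
Why: Base-catalysed transesterification of the cyclic carbonate with methanol releases the cis-diol without touching benzyl ethers or stereocentres.

Step 11
Reactants: 16 hexa-O-benzyl ether of the target
Product: 17 (2R,3R,4R)-6-[(2S,4S)-7,8-dihydroxy-2-(4-hydroxyphenyl)-3,4-dihydro-2H-chromen-4-yl]-2-(4-hydroxyphenyl)-3,4-dihydro-2H-chromene-3,4,7,8-tetrol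
Conditions: H2 (1 atm), Pd(OH)2/C, THF/MeOH, rt
Reagents that add atoms: none
Why: Hydrogenolysis of the six aryl benzyl ethers under neutral conditions at low pressure, where they should be cleaved faster than the secondary benzylic C4 hydroxyl and the cyclic benzylic ethers of the two pyran rings.

## Compound list

1 | 3-fluorobenzene-1,2-diol (3-fluorocatechol) | Oc1cccc(F)c1O | starting material
2 | 1,2-bis(benzyloxy)-3-fluorobenzene | Fc1cccc(OCc2ccccc2)c1OCc1ccccc1 | intermediate
3 | [3,4-bis(benzyloxy)-2-fluorophenyl]lithium (not isolated) | [Li]c1ccc(OCc2ccccc2)c(OCc2ccccc2)c1F | intermediate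
4 | 1-[3,4-bis(benzyloxy)-2-fluorophenyl]ethan-1-one | CC(=O)c1ccc(OCc2ccccc2)c(OCc2ccccc2)c1F | intermediate
5 | ({1-[3,4-bis(benzyloxy)-2-fluorophenyl]ethenyl}oxy)trimethylsilane | C=C(O[Si](C)(C)C)c1ccc(OCc2ccccc2)c(OCc2ccccc2)c1F | intermediate
6 | 4-(benzyloxy)benzaldehyde | O=Cc1ccc(OCc2ccccc2)cc1 | starting material
7 | (3S)-3-[4-(benzyloxy)phenyl]-1-[3,4-bis(benzyloxy)-2-fluorophenyl]-3-[(trimethylsilyl)oxy]propan-1-one (not isolated) | C[Si](C)(C)O[C@@H](CC(=O)c1ccc(OCc2ccccc2)c(OCc2ccccc2)c1F)c1ccc(OCc2ccccc2)cc1 | intermediate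
8 | (2S)-7,8-bis(benzyloxy)-2-[4-(benzyloxy)phenyl]-2,3-dihydro-4H-chromen-4-one | O=C1C[C@@H](c2ccc(OCc3ccccc3)cc2)Oc2c1ccc(OCc1ccccc1)c2OCc1ccccc1 | intermediate
9 | (2S,4S)-7,8-bis(benzyloxy)-2-[4-(benzyloxy)phenyl]-3,4-dihydro-2H-chromen-4-ol (2,4-cis) | O[C@H]1C[C@@H](c2ccc(OCc3ccccc3)cc2)Oc2c1ccc(OCc1ccccc1)c2OCc1ccccc1 | intermediate
10 | (2S)-7,8-bis(benzyloxy)-2-[4-(benzyloxy)phenyl]-2H-chromene | C1=C[C@@H](c2ccc(OCc3ccccc3)cc2)Oc2c1ccc(OCc1ccccc1)c2OCc1ccccc1 | intermediate
11 | 4-acetoxy-3-iodo-7,8-bis(benzyloxy)-2-[4-(benzyloxy)phenyl]chroman, iodine trans to the 2-aryl group and acetoxy cis to it (not isolated) | c1cc2c(c(OCc3ccccc3)c1OCc1ccccc1)O[C@H](c1ccc(OCc3ccccc3)cc1)[C@@H](I)[C@@H]2OC(C)=O | intermediate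
12 | 4-O-acetyl derivative of diol 13, all-cis (drawn as the 4-acetate; the 3-acetate formed by acyl shift gives the same diol; not isolated) | c1cc2c(c(OCc3ccccc3)c1OCc1ccccc1)O[C@H](c1ccc(OCc3ccccc3)cc1)[C@H](O)[C@@H]2OC(C)=O | intermediate
13 | (2R,3R,4R)-7,8-bis(benzyloxy)-2-[4-(benzyloxy)phenyl]-3,4-dihydro-2H-chromene-3,4-diol (2,3-cis-3,4-cis) | c1cc2c(c(OCc3ccccc3)c1OCc1ccccc1)O[C@H](c1ccc(OCc3ccccc3)cc1)[C@H](O)[C@@H]2O | intermediate
14 | cyclic 3,4-carbonate of diol 13 (cis-fused 1,3-dioxolan-2-one on C3/C4, cis to the 2-aryl group) | c1cc2c(c(OCc3ccccc3)c1OCc1ccccc1)O[C@H](c1ccc(OCc3ccccc3)cc1)[C@@H]3OC(=O)O[C@H]23 | intermediate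
15 | hexa-O-benzyl ether lower-3,4-carbonate of the target (upper C4 to lower C6; upper 2,4-trans) | C(c5ccccc5)Oc1ccc([C@@H]2C[C@@H](c3cc4c(c(OCc5ccccc5)c3OCc5ccccc5)O[C@H](c3ccc(OCc5ccccc5)cc3)[C@@H]6OC(=O)O[C@H]46)c3ccc(OCc5ccccc5)c(OCc5ccccc5)c3O2)cc1 | intermediate
16 | hexa-O-benzyl ether of the target (lower 3,4-diol free) | C(c5ccccc5)Oc1ccc([C@@H]2C[C@@H](c3cc4c(c(OCc5ccccc5)c3OCc5ccccc5)O[C@H](c3ccc(OCc5ccccc5)cc3)[C@H](O)[C@@H]4O)c3ccc(OCc5ccccc5)c(OCc5ccccc5)c3O2)cc1 | intermediate
17 | (2R,3R,4R)-6-[(2S,4S)-7,8-dihydroxy-2-(4-hydroxyphenyl)-3,4-dihydro-2H-chromen-4-yl]-2-(4-hydroxyphenyl)-3,4-dihydro-2H-chromene-3,4,7,8-tetrol | Oc1ccc([C@@H]2C[C@@H](c3cc4c(c(O)c3O)O[C@H](c3ccc(O)cc3)[C@H](O)[C@@H]4O)c3ccc(O)c(O)c3O2)cc1 | target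

## Step count and risks

Total step count: 11.
Longest linear sequence: 11 steps (1 → 2 → 4 → 5 → 8 → 9 → 10 → 13 → 14 → 15 → 16 → 17); compound 9 enters step 9 a second time as the upper unit.

**Step 4 (proposed method).** The unmasked alkoxide may fragment by retro-aldol cleavage, or be lost by enolisation and elimination to the chalcone, faster than it closes the ring; the aldol addition may also give insufficient facial selectivity. The fallback reaches the flavanone by conjugate arylation of a chromone, with known chemistry throughout; it sets out from 4 and returns at 8. Displacement of the activated fluoride of 4 by hydroxide (KOH, DMSO/H2O, 80 °C) should give 1-[3,4-bis(benzyloxy)-2-hydroxyphenyl]ethan-1-one F1. Condensation with N,N-dimethylformamide dimethyl acetal should give (2E)-1-[3,4-bis(benzyloxy)-2-hydroxyphenyl]-3-(dimethylamino)prop-2-en-1-one F2, which should cyclise in aqueous HCl with loss of dimethylamine to 7,8-bis(benzyloxy)-4H-chromen-4-one F3. Enantioselective conjugate addition of 4-(benzyloxy)phenylboronic acid to F3, catalysed by Pd(OCOCF3)2 and the enantiomer of the tert-butyl pyridine-oxazoline ligand that gives the 2S product, should return flavanone 8.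

**Step 7.** Electrophilic iodination of the alkoxyarene rings may compete with addition to the alkene, the iodo acetate may lose acetic acid to a vinyl iodide, or C4 may lose its configuration through benzylic ionisation of the acetoxonium ion. The fallback installs the 3-oxygen at the ketone level and inverts it; it sets out from 8 and returns at 13. Soft enolisation of 8 (TMSOTf, Et3N) should give (2S)-7,8-bis(benzyloxy)-2-[4-(benzyloxy)phenyl]-4-[(trimethylsilyl)oxy]-2H-chromene F4. Rubottom oxidation with dimethyldioxirane from the face opposite to the 2-aryl group, followed by desilylation, should give the trans-dihydroflavonol (2R,3R)-7,8-bis(benzyloxy)-2-[4-(benzyloxy)phenyl]-3-hydroxy-2,3-dihydro-4H-chromen-4-one F5. Mitsunobu inversion at C3 (4-nitrobenzoic acid, PPh3, diisopropyl azodicarboxylate) should give (2R,3S)-7,8-bis(benzyloxy)-2-[4-(benzyloxy)phenyl]-4-oxo-3,4-dihydro-2H-chromen-3-yl 4-nitrobenzoate F6. NaBH4 should reduce the ketone from the face opposite to the axial ester to (2R,3R,4R)-7,8-bis(benzyloxy)-2-[4-(benzyloxy)phenyl]-4-hydroxy-3,4-dihydro-2H-chromen-3-yl 4-nitrobenzoate F7, and methanolysis (K2CO3, MeOH) should give diol 13.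

**Step 9.** The cation from 9 may be consumed by ring A of its own kind (oligomerisation through its free C6), and some attack at C5 of the nucleophile may occur. The fallback blocks the competing position of the electrophile with bromine so that the partners can be used in equal amounts; it sets out from 8 and returns at 17. Bromination of 8 with N-bromosuccinimide in MeCN, at the ring A position ortho to 7-OBn and para to O1, should give (2S)-7,8-bis(benzyloxy)-2-[4-(benzyloxy)phenyl]-6-bromo-2,3-dihydro-4H-chromen-4-one F8. NaBH4 should give (2S,4S)-7,8-bis(benzyloxy)-2-[4-(benzyloxy)phenyl]-6-bromo-3,4-dihydro-2H-chromen-4-ol F9. Union of F9 with 14 under the conditions of step 9 should give the upper-6-bromo analogue of 15 F10; methanolysis of the carbonate (K2CO3, MeOH/THF) should give the upper-6-bromo analogue of 16 F11. Hydrogenolysis over Pd(OH)2/C with Et3N should remove the bromine together with the benzyl groups and give 17.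

## Further compounds

F1 | step 4 | 1-[3,4-bis(benzyloxy)-2-hydroxyphenyl]ethan-1-one | CC(=O)c1ccc(OCc2ccccc2)c(OCc2ccccc2)c1O
F2 | step 4 | (2E)-1-[3,4-bis(benzyloxy)-2-hydroxyphenyl]-3-(dimethylamino)prop-2-en-1-one | CN(C)/C=C/C(=O)c1ccc(OCc2ccccc2)c(OCc2ccccc2)c1O
F3 | step 4 | 7,8-bis(benzyloxy)-4H-chromen-4-one | O=c1ccoc2c1ccc(OCc1ccccc1)c2OCc1ccccc1
F4 | step 7 | (2S)-7,8-bis(benzyloxy)-2-[4-(benzyloxy)phenyl]-4-[(trimethylsilyl)oxy]-2H-chromene | C[Si](C)(C)OC1=C[C@@H](c2ccc(OCc3ccccc3)cc2)Oc2c1ccc(OCc1ccccc1)c2OCc1ccccc1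
F5 | step 7 | (2R,3R)-7,8-bis(benzyloxy)-2-[4-(benzyloxy)phenyl]-3-hydroxy-2,3-dihydro-4H-chromen-4-one | O=C1[C@H](O)[C@@H](c2ccc(OCc3ccccc3)cc2)Oc2c1ccc(OCc1ccccc1)c2OCc1ccccc1
F6 | step 7 | (2R,3S)-7,8-bis(benzyloxy)-2-[4-(benzyloxy)phenyl]-4-oxo-3,4-dihydro-2H-chromen-3-yl 4-nitrobenzoate | O=C1[C@@H](OC(=O)c2ccc([N+](=O)[O-])cc2)[C@@H](c2ccc(OCc3ccccc3)cc2)Oc2c1ccc(OCc1ccccc1)c2OCc1ccccc1
F7 | step 7 | (2R,3R,4R)-7,8-bis(benzyloxy)-2-[4-(benzyloxy)phenyl]-4-hydroxy-3,4-dihydro-2H-chromen-3-yl 4-nitrobenzoate | c1cc2c(c(OCc3ccccc3)c1OCc1ccccc1)O[C@H](c1ccc(OCc3ccccc3)cc1)[C@H](OC(=O)c1ccc([N+](=O)[O-])cc1)[C@@H]2O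
F8 | step 9 | (2S)-7,8-bis(benzyloxy)-2-[4-(benzyloxy)phenyl]-6-bromo-2,3-dihydro-4H-chromen-4-one | O=C1C[C@@H](c2ccc(OCc3ccccc3)cc2)Oc2c1cc(Br)c(OCc1ccccc1)c2OCc1ccccc1
F9 | step 9 | (2S,4S)-7,8-bis(benzyloxy)-2-[4-(benzyloxy)phenyl]-6-bromo-3,4-dihydro-2H-chromen-4-ol | O[C@H]1C[C@@H](c2ccc(OCc3ccccc3)cc2)Oc2c1cc(Br)c(OCc1ccccc1)c2OCc1ccccc1
F10 | step 9 | upper-6-bromo analogue of 15 | C(c5ccccc5)Oc1ccc([C@@H]2C[C@@H](c3cc4c(c(OCc5ccccc5)c3OCc5ccccc5)O[C@H](c3ccc(OCc5ccccc5)cc3)[C@@H]6OC(=O)O[C@H]46)c3cc(Br)c(OCc5ccccc5)c(OCc5ccccc5)c3O2)cc1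
F11 | step 9 | upper-6-bromo analogue of 16 | C(c5ccccc5)Oc1ccc([C@@H]2C[C@@H](c3cc4c(c(OCc5ccccc5)c3OCc5ccccc5)O[C@H](c3ccc(OCc5ccccc5)cc3)[C@H](O)[C@@H]4O)c3cc(Br)c(OCc5ccccc5)c(OCc5ccccc5)c3O2)cc1
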